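**Assumption:** the target SMILES has no stereocentre, stereogenic axis or configurable double bond, so the compound is achiral and is made as drawn; there is no enantiomer to select.

## Retrosynthetic overview

1. Rings A and B are bought intact. Ring C (the pyranone) is the only ring made and is closed last, O1–C2, by 6-endo addition of the phenol of ynone 8 to its triple bond.
2. Key disconnection C4–C3 of ynone 8: the acyl anion of salicylaldehyde 5 (Breslow intermediate of a carbene catalyst) plus an alkynyl cation equivalent, the alkynyl(mesityl)iodonium salt 7.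
3. 5 comes from 1,2,3,5-tetramethoxybenzene 1 by formylation and chelation-controlled mono-demethylation; 7 comes from 5-ethynyl-1,2,3-trimethoxybenzene 6.

## Route

**Step 1**
Reactants: 1 ring-A arene 1,2,3,5-tetramethoxybenzene
Product: 3 ring-A aldehyde 2,3,4,6-tetramethoxybenzaldehyde, via iminium salt 2 (not isolated)
Conditions: POCl3 (1.3 equiv), DMF, 0 → 60 °C; then H2O, 0 °C → rt
Reagents that add atoms: N,N-dimethylformamide CN(C)C=O; water O
Why: Vilsmeier–Haack formylation: the chloroiminium electrophile attacks one of the two equivalent C–H positions of 1, each flanked by two methoxy groups, and iminium salt 2 is hydrolysed to the aldehyde on work-up; no stereocentre is formed.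

**Step 2**
Reactants: 3 ring-A aldehyde 2,3,4,6-tetramethoxybenzaldehyde
Product: 5 ring-A salicylaldehyde 2-hydroxy-3,4,6-trimethoxybenzaldehyde, via aryloxydichloroborane 4 (not isolated)
Conditions: BCl3 (1.1 equiv), CH2Cl2, −78 → 0 °C; then H2O
Reagents that add atoms: none
Why: Chelation-controlled Lewis-acid ether cleavage: BCl3 bound to the formyl oxygen dealkylates an ortho methoxy group, and the 2-OMe (twisted out of plane between CHO and 3-OMe, hence more basic and strained) is expected to go before the 6-OMe, the six-membered boron chelate 4 then stopping further cleavage; no stereocentre is formed.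

**Step 3**
Reactants: 6 ring-B alkyne 5-ethynyl-1,2,3-trimethoxybenzene
Product: 7 mesityl[(3,4,5-trimethoxyphenyl)ethynyl]iodonium tosylate
Conditions: MesI(OAc)2 (1.05 equiv), TsOH·H2O (1.05 equiv), MeCN, rt, 30 min; then 6, CH2Cl2, 0 °C → rt; Et2O precipitation
Reagents that add atoms: [bis(acetoxy)iodo]mesitylene CC(=O)OI(OC(C)=O)c1c(C)cc(C)cc1C; p-toluenesulfonic acid monohydrate Cc1ccc(S(=O)(=O)O)cc1.O
Why: Koser-type alkynyliodonium synthesis: the [hydroxy(tosyloxy)iodo]mesitylene formed in the flask is attacked by the terminal alkyne and loses water to give the alkynyl(aryl)iodonium tosylate, mesityl being a bulky ligand on trivalent iodine that is not transferred; no stereocentre is formed.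

**Step 4**
Reactants: 5 ring-A salicylaldehyde 2-hydroxy-3,4,6-trimethoxybenzaldehyde; 7 mesityl[(3,4,5-trimethoxyphenyl)ethynyl]iodonium tosylate (1.3 equiv)
Product: 9 bannamurpanisin (5,7,8-trimethoxy-2-(3,4,5-trimethoxyphenyl)-4H-chromen-4-one), via o-hydroxyaryl ynone 8 (not isolated)
Conditions: 2-(pentafluorophenyl)-6,7-dihydro-5H-pyrrolo[2,1-c][1,2,4]triazol-2-ium tetrafluoroborate (20 mol %), N,N,N',N'-tetramethylethylenediamine (2.5 equiv), toluene, −40 → −20 °C; then 4-(dimethylamino)pyridine (30 mol %), DMF, rt
Reagents that add atoms: none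
Why: Proposed new method: the triazolylidene adds to the formyl group of 5 to give a Breslow intermediate (acyl anion equivalent, the ortho OH acting as proton shuttle), which displaces iodomesitylene at the acetylenic carbon of 7 and collapses to ynone 8 with release of the carbene; 4-(dimethylamino)pyridine then adds to the ynone β-carbon so that the phenol closes ring C in the 6-endo sense by addition–elimination; the closest known reactions are the carbene-catalysed C–H alkynylation of heteroaryl aldehydes with alkynyl(aryl)iodonium salts and the amine-catalysed 6-endo cyclisation of o-hydroxyaryl ynones to flavones, here merged and extended to a free, electron-rich salicylaldehyde; no stereocentre is formed.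

## Compound list

1 | 1,2,3,5-tetramethoxybenzene | COc1cc(OC)c(OC)c(OC)c1 | starting material
2 | N,N-dimethyl-1-(2,3,4,6-tetramethoxyphenyl)methaniminium dichlorophosphate | COc1cc(OC)c(C=[N+](C)C)c(OC)c1OC.[O-]P(=O)(Cl)Cl | intermediate (not isolated)
3 | 2,3,4,6-tetramethoxybenzaldehyde | COc1cc(OC)c(C=O)c(OC)c1OC | intermediate
4 | dichloro(2-formyl-3,5,6-trimethoxyphenoxy)borane | COc1cc(OC)c(C=O)c(OB(Cl)Cl)c1OC | intermediate (not isolated)
5 | 2-hydroxy-3,4,6-trimethoxybenzaldehyde | COc1cc(OC)c(C=O)c(O)c1OC | intermediate
6 | 5-ethynyl-1,2,3-trimethoxybenzene | C#Cc1cc(OC)c(OC)c(OC)c1 | starting material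
7 | mesityl[(3,4,5-trimethoxyphenyl)ethynyl]iodonium 4-methylbenzenesulfonate | COc1cc(C#C[I+]c2c(C)cc(C)cc2C)cc(OC)c1OC.Cc1ccc(S(=O)(=O)[O-])cc1 | intermediate
8 | 1-(2-hydroxy-3,4,6-trimethoxyphenyl)-3-(3,4,5-trimethoxyphenyl)prop-2-yn-1-one | COc1cc(OC)c(C(=O)C#Cc2cc(OC)c(OC)c(OC)c2)c(O)c1OC | intermediate (not isolated)
9 | bannamurpanisin, 5,7,8-trimethoxy-2-(3,4,5-trimethoxyphenyl)-4H-chromen-4-one (achiral) | COc1cc(-c2cc(=O)c3c(OC)cc(OC)c(OC)c3o2)cc(OC)c1OC | target

## Step count and risks

Total step count: 4. Longest linear sequence: 3 steps (1 → 3 → 5 → 9, steps 1, 2 and 4); step 3 is a one-step side branch.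

**Most likely to fail, first: step 4.** Breslow-intermediate formation on a 2,6-disubstituted, very electron-rich aldehyde may be slow. The free phenol or the carbene itself may be alkynylated by 7. The ynone may close 5-exo to the aurone. The fallback sets out from 5 and comes back to the route at 9, replacing the catalytic acyl anion by a stoichiometric one with an epoxide partner. 5 is condensed with propane-1,3-dithiol (BF3·OEt2, CH2Cl2, 0 °C) to the dithiane 2-(1,3-dithian-2-yl)-3,5,6-trimethoxyphenol F1. n-BuLi (2.2 equiv, THF, −30 °C) gives its phenoxide/dithianyl dianion, which opens racemic 2-(3,4,5-trimethoxyphenyl)oxirane F2 at the CH2 carbon. F2 is made from commercial 3,4,5-trimethoxybenzaldehyde, COc1cc(C=O)cc(OC)c1OC, with trimethylsulfonium iodide and NaH in DMSO/THF. The opening gives the racemic alcohol 2-{2-[2-hydroxy-2-(3,4,5-trimethoxyphenyl)ethyl]-1,3-dithian-2-yl}-3,5,6-trimethoxyphenol F3. I2 (20 mol %) in DMSO at 120 °C then unmasks the ketone, dehydrates the aldol to the 2'-hydroxychalcone and cyclises and dehydrogenates it to 9; the carbinol stereocentre is lost on the way.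

**Second: step 3.** The acidic trivalent-iodine reagent may attack the electron-rich ring B or add tosylate across the alkyne instead of giving the alkynyl salt. The fallback sets out from 6 and comes back at 7, moving the alkynyl group from boron to iodine under nearly neutral conditions. 6 is deprotonated (n-BuLi, THF, −78 °C) and quenched with 2-isopropoxy-4,4,5,5-tetramethyl-1,3,2-dioxaborolane to give the alkynyl boronate 4,4,5,5-tetramethyl-2-[(3,4,5-trimethoxyphenyl)ethynyl]-1,3,2-dioxaborolane F4. F4 exchanges boron for trivalent iodine with MesI(OAc)2 and TsOH·H2O in CH2Cl2/2,2,2-trifluoroethanol at rt to give 7.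

**Third: step 2.** The 6-OMe could be cleaved in place of, or along with, the 2-OMe. The product is checked by NOE: H5 of 5 shows contacts to two methoxy groups, whereas the unwanted 6-hydroxy isomer shows one. The fallback sets out from 1 and comes back at 5, making the C–C bond and cleaving the ether in one aluminium-templated operation. 1 is treated with dichloromethyl methyl ether and AlCl3 (2.5 equiv, CH2Cl2, 0 °C → rt). The racemic chloro ether 2-[chloro(methoxy)methyl]-1,3,4,5-tetramethoxybenzene F5 collapses in the flask to the AlCl3 complex of 3, whose chelate removes the flanked ortho methyl group before aqueous work-up releases 5. This relies on the same chelation preference as step 2, so it answers over-cleavage and handling problems more than a wrong intrinsic selectivity.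

## Further compounds

F1 | step 4 | 2-(1,3-dithian-2-yl)-3,5,6-trimethoxyphenol | COc1cc(OC)c(C2SCCCS2)c(O)c1OC
F2 | step 4 | 2-(3,4,5-trimethoxyphenyl)oxirane (racemic) | COc1cc(C2CO2)cc(OC)c1OC
F3 | step 4 | 2-{2-[2-hydroxy-2-(3,4,5-trimethoxyphenyl)ethyl]-1,3-dithian-2-yl}-3,5,6-trimethoxyphenol (racemic) | COc1cc(OC)c(C2(CC(O)c3cc(OC)c(OC)c(OC)c3)SCCCS2)c(O)c1OC
F4 | step 3 | 4,4,5,5-tetramethyl-2-[(3,4,5-trimethoxyphenyl)ethynyl]-1,3,2-dioxaborolane | COc1cc(C#CB2OC(C)(C)C(C)(C)O2)cc(OC)c1OC
F5 | step 2 | 2-[chloro(methoxy)methyl]-1,3,4,5-tetramethoxybenzene (racemic) | COc1cc(OC)c(C(Cl)OC)c(OC)c1OC
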